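## Analysis of the target

Target 15 is a flavonol: a 4H-chromen-4-one made of benzo ring A and pyranone ring C, with an unsubstituted phenyl ring B on C2. It has no stereocentre, so the task is one of regiochemistry and of telling four oxygen atoms apart. Ring A is substituted at every carbon except C6, with a hydroxyl at C5 that is hydrogen-bonded to the C4 carbonyl, a methyl ether at C7 and a butanoate ester at C8, and ring C carries an enolic hydroxyl at C3. The aryl ester is the most fragile group, since base or nucleophiles cleave it and the phenol set free is a 5,8-hydroquinone monoether that oxidises easily to a quinone. The 3-hydroxyl is acidic and acylates more readily than the chelated 5-hydroxyl, so the ester cannot simply be put on last. The synthesis is hard because the contiguous 5,7,8-oxygen pattern must be set without the 5,6,7 isomer (the two arise together whenever ring C can close on either of two ortho hydroxyls), and because the four oxygens end in three different states. The strategy rests on ring C: C4 is an aroyl carbon on C4a and C2 carries both O1 and the phenyl group, so cutting C3–C4 leads back to an aldehyde and an aryl 1-phenylvinyl ether, and a radical formed at C2 by attack on C3 is tertiary, benzylic and oxygen-stabilised.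

## Retrosynthetic reasoning

**O5–CH3 (15 from 14).** The last bond cut is the methyl–oxygen bond at O5. Of the two methyl ethers in 14, only the one peri to the C4 carbonyl can be reached by a chelating Lewis acid, so the 7-methyl ether and the ester at O8 should be left alone. Keeping O5 methylated until the end means that ring closure and the oxidation of ring C are run without a free phenol.

**C3–O (14 from 12 through 13).** The 3-hydroxyl is taken off next. A dioxirane should transfer oxygen to the C2=C3 double bond of 12 to give epoxide 13. Acid opens 13 at C2, where the cation is stabilised by O1 and the phenyl group, and loss of the C3 proton gives the enol 14. The hydroxyl is introduced after ring C exists because the ring-forming step needs hydrogen, not oxygen, at C3.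

**O8–acyl and O8–Si (12 from 9 and 10 through 11).** The ester is exchanged for a silyl ether. Fluoride frees phenoxide 11 from 9, and anhydride 10 acylates it in the same flask. Doing this before the 3-hydroxyl exists removes the only competing nucleophile, and it keeps the oxidation-prone phenol 11 from being isolated.

**C3–C4 (9 from 8), the key disconnection.** Ring C is opened between the aroyl carbon C4 and C3. This leaves aldehyde 8, in which the future C4 is the formyl carbon and the future C2–C3 unit is a 1-phenylvinyl group on the ortho oxygen. Cutting here, and not at O1–C2 or C2–C3, avoids any acetophenone or 1,3-diketone intermediate and any closure that could choose between two hydroxyls. The forward reaction must turn the formyl C–H bond into an acyl radical, close it 6-endo onto the alkene CH2, and oxidise the resulting C2 radical to the pyranone.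

**O1–C2 (8 from 6 and 7).** The vinyl–oxygen bond cannot be made by substitution at an sp2 carbon, so it is cut to phenol 6 and alkenylboronic acid 7. These are joined by copper-promoted oxidative coupling, which tolerates the aldehyde and the silyl ether.

**O–Si (6 from 5).** The two hydroxyls of 5 differ. The one ortho to the aldehyde is tied up in a strong hydrogen bond, and the other is free. Silylation should take the free one, and any silyl migration would run toward the same isomer because it keeps the chelate.

**C–CHO (5 from 3 through 4).** The aldehyde carbon is removed from the only ring carbon of catechol 3 that is ortho to a hydroxyl. A magnesium phenoxide delivers formaldehyde to that carbon to give alcohol 4, and a second formaldehyde oxidises 4 to the aldehyde. The other ring CH lies between two methyl ethers and cannot be reached this way.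

**Aryl C–O (3 from 1 through 2).** The second catechol oxygen comes from the formyl group of commercial aldehyde 1 by Dakin oxidation through formate 2. Aldehyde 1 already holds both methyl ethers in their final positions.

## Alternatives that were turned down

**Alternative 1: ring A by folding a masked tetraketide.** The cut is C4a–C8a. The precursor would be the pyranone A2, 3-(benzyloxy)-4-methoxy-6-[(E)-2-oxo-4-phenylbut-3-en-1-yl]-2H-pyran-2-one, whose lactone carbonyl is the future C8a. In the forward step, Mg(OMe)2 in methanol opens the lactone, the methylene between the two ketones attacks the released ester in a Claisen condensation, and aromatisation gives chalcone A1, (E)-3'-(benzyloxy)-2',6'-dihydroxy-4'-methoxychalcone.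

- For it: one step makes ring A with all its oxygens placed and the three-carbon chain attached, and the benzyl ether marks the future O8.
- Against it: A1 has two free hydroxyls flanking the ketone. Only closure through the one next to the benzyloxy group gives the 5,7,8 series; the other gives the 5,6,7 isomer, and nothing in A1 clearly favours the hindered oxygen. Oxidative closure of a chalcone with an oxygen at C6' under Algar–Flynn–Oyamada conditions tends to give aurones, not flavonols. A2 itself needs several steps, and aldol folding or methoxide addition to the enone can compete with the Claisen step.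
- Comparison: it is stronger in that it builds ring A and its oxygenation at once from an acyclic chain. The chosen route offers a ring C closure with only one oxygen able to take part, and it is not longer.

**Alternative 2: ring A by cyclobutenone ring expansion.** The cut is C4a–C5. The precursor would be A4, 4-[5-(benzyloxy)-4-oxo-6-phenyl-4H-pyran-2-yl]-4-hydroxy-3-methoxycyclobut-2-en-1-one, made by adding a metalated pyranone to a squarate-derived dione. Heating opens the four-membered ring to a vinylketene, the ketene carbon bonds to pyranone C5 in a six-electron closure, and tautomerisation gives the hydroquinone A3, 3-(benzyloxy)-5,8-dihydroxy-7-methoxyflavone.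

- For it: the 5,8-dioxygenation and the 7-methoxy group are fixed by the cyclobutenone, and the 3-oxygen and phenyl group are present from the start. A3 needs only acylation of the unchelated 8-hydroxyl and hydrogenolysis, with no demethylation and no late oxidation at C3. On oxidation-state economy and endgame length it is stronger than the chosen route.
- Against it: metalation of a 3-alkoxy-4-pyranone at C6 competes with attack on the carbonyl and ring opening. Addition to the unsymmetrical dione must be regioselective. The ketene can be trapped by its own hydroxyl to give a butenolide when the pi partner is poor. A3 is an air-sensitive hydroquinone.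
- Comparison: the risk is spread over three uncertain operations. The chosen route concentrates it in one step, which can be bypassed by known chemistry from the same intermediate 6.

**Alternative 3: thermal acylketene annulation of the free catechol.** The cuts are C4–C4a and O1–C2. Catechol 3 would be heated with the keto ester A6, ethyl 2-(benzyloxy)-3-oxo-3-phenylpropanoate. This should lose ethanol to an acylketene that C-acylates the ring, and cyclodehydration would give A5, 3-(benzyloxy)-8-hydroxy-5,7-dimethoxyflavone.

- For it: this is the shortest plan. Ring C, the 3-oxygen and the phenyl group arrive in one step from compound 3, and acylation followed by one Lewis acid deprotection would finish the synthesis. On step economy it is clearly stronger.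
- Against it: an acylketene reacts first at oxygen, and 3 has two hydroxyls. The aryl keto ester so formed can close the Pechmann way to a coumarin. C-acylation must occur at the carbon ortho to the hydroxyl and not at the carbon between the two methyl ethers. The temperatures such annulations need are hard on a benzyl ether alpha to two carbonyls and on an electron-rich catechol.
- Comparison: the chosen route is longer, but each bond of ring C is formed in a separate, defined event whose regiochemistry is set by where the aldehyde and the vinyl ether sit.

Key step: step 5

## Route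

**Step 1**
Reactants: 1 2-hydroxy-4,6-dimethoxybenzaldehyde
Product: 3 3,5-dimethoxybenzene-1,2-diol, via aryl formate 2 (not isolated)
Conditions: 30% H2O2, NaOH (aq), THF, 0 °C, N2; then 1 M HCl
Reagents that add atoms: hydrogen peroxide, OO
Why: Dakin oxidation: hydroperoxide adds to the aldehyde, the electron-rich aryl group migrates to oxygen to give formate 2, and hydroxide cleaves the formate. Working cold under nitrogen and acidifying promptly should protect the electron-rich catechol from air oxidation.

**Step 2**
Reactants: 3 3,5-dimethoxybenzene-1,2-diol
Product: 5 2,3-dihydroxy-4,6-dimethoxybenzaldehyde, via hydroxymethyl catechol 4 (not isolated)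
Conditions: MgCl2 (3 equiv), Et3N (6 equiv), (CH2O)n, MeCN, reflux, N2; then 1 M HCl
Reagents that add atoms: paraformaldehyde (as formaldehyde), C=O
Why: Magnesium-mediated ortho-formylation of a phenol: the magnesium phenoxide binds formaldehyde and delivers it to the only ring carbon ortho to a hydroxyl, and the magnesium alkoxide of 4 is oxidised to the aldehyde by hydride transfer to a second formaldehyde. The other ring CH sits between two methyl ethers and has no phenoxide next to it.

**Step 3**
Reactants: 5 2,3-dihydroxy-4,6-dimethoxybenzaldehyde
Product: 6 3-[(tert-butyldimethylsilyl)oxy]-2-hydroxy-4,6-dimethoxybenzaldehyde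
Conditions: TBSCl (1.05 equiv), imidazole, CH2Cl2, 0 °C
Reagents that add atoms: tert-butyldimethylsilyl chloride, CC(C)(C)[Si](C)(C)Cl
Why: Selective silylation of the hydroxyl that is not chelated to the aldehyde. A 1,4-silyl shift between the two oxygens would lead to the same isomer, because it keeps the stronger hydrogen bond and the more acidic phenol free.

**Step 4**
Reactants: 6 3-[(tert-butyldimethylsilyl)oxy]-2-hydroxy-4,6-dimethoxybenzaldehyde; 7 1-phenylvinylboronic acid
Product: 8 3-[(tert-butyldimethylsilyl)oxy]-4,6-dimethoxy-2-[(1-phenylethenyl)oxy]benzaldehyde
Conditions: Cu(OAc)2 (2 equiv), pyridine, 4 Å MS, CH2Cl2, dry air, rt; 7 in excess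
Reagents that add atoms: none
Why: Chan–Lam O-alkenylation of a phenol: the copper phenoxide undergoes transmetalation with the alkenylboronic acid, and C–O reductive elimination from the oxidised copper centre gives the aryl vinyl ether. The conditions are near neutral, so the aldehyde and the silyl ether should be untouched.

**Step 5**
Reactants: 8 3-[(tert-butyldimethylsilyl)oxy]-4,6-dimethoxy-2-[(1-phenylethenyl)oxy]benzaldehyde
Product: 9 8-[(tert-butyldimethylsilyl)oxy]-5,7-dimethoxy-2-phenyl-4H-chromen-4-one
Conditions: DTBP (3 equiv), Cu(OAc)2 (5 mol%), PhCl (0.02 M), 120 °C, Ar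
Reagents that add atoms: none
Why: Proposed new method: thermal homolysis of DTBP gives tert-butoxyl radicals, which abstract the weak formyl hydrogen of 8 to give an aroyl radical that loses CO only slowly. The acyl carbon adds to the unsubstituted CH2 terminus of the 1-phenylvinyl ether in a 6-endo-trig closure, which forms the C3–C4 bond and ring C and leaves a tertiary radical at C2 stabilised by both the phenyl group and O1. This electron-rich radical is oxidised, by divalent copper that the peroxide regenerates or by the peroxide itself, to the 2-phenyl oxocarbenium ion, and loss of a C3 proton gives the pyranone of 9. The closest known reaction types are the peroxide-initiated acyl radical cyclisations of 2-(allyloxy)benzaldehydes to chroman-4-ones and of 2-aryloxybenzaldehydes to xanthones; closure onto a 1,1-disubstituted enol ether with oxidative rearomatisation has not been shown. No stereocentre is formed. The step needs 6-endo over 5-exo selectivity, and the substrate secures it because 5-exo attack would have to hit the fully substituted, oxygen-bearing alkene carbon and would leave an unstabilised primary radical. It also needs hydrogen abstraction at the aldehyde only, which the silyl group at O8 supports because it has no weak C–H bond, and the methyl ether C–H bonds are much stronger than the formyl C–H bond.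

**Step 6**
Reactants: 9 8-[(tert-butyldimethylsilyl)oxy]-5,7-dimethoxy-2-phenyl-4H-chromen-4-one; 10 butyric anhydride
Product: 12 5,7-dimethoxy-4-oxo-2-phenyl-4H-chromen-8-yl butanoate, via 8-hydroxy-5,7-dimethoxyflavone phenoxide 11 (not isolated)
Conditions: TBAF (Bu4NF, 1.1 equiv), THF, 0 °C, Ar; then (PrCO)2O (3 equiv), 0 °C to rt
Reagents that add atoms: none
Why: Fluoride cleaves the aryl silyl ether, and the tetrabutylammonium phenoxide 11 is acylated in the same flask by anhydride 10. The oxidation-prone phenol is never isolated, and no other hydroxyl is present to compete.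

**Step 7**
Reactants: 12 5,7-dimethoxy-4-oxo-2-phenyl-4H-chromen-8-yl butanoate
Product: 14 3-hydroxy-5,7-dimethoxy-4-oxo-2-phenyl-4H-chromen-8-yl butanoate, via flavone 2,3-epoxide 13 (not isolated)
Conditions: DMDO (acetone solution, excess), CH2Cl2, 0 °C to rt, dark; evaporate; then TsOH (cat.), CH2Cl2, rt
Reagents that add atoms: dimethyldioxirane, CC1(C)OO1
Why: Dioxirane epoxidation of the flavone C2=C3 bond under neutral conditions gives the racemic, cis-fused epoxide 13. Acid opens it at C2 to the cation stabilised by O1 and phenyl, and loss of the C3 proton gives the 3-hydroxyflavone. The ester and the methyl ethers should be inert to both reagents.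

**Step 8**
Reactants: 14 3-hydroxy-5,7-dimethoxy-4-oxo-2-phenyl-4H-chromen-8-yl butanoate
Product: 15 3,5-dihydroxy-7-methoxy-4-oxo-2-phenyl-4H-chromen-8-yl butanoate
Conditions: BCl3 (3 equiv), CH2Cl2, −78 to 0 °C; then cold H2O
Reagents that add atoms: none
Why: Chelation-directed demethylation: boron bound to the C4 carbonyl activates only the peri 5-methyl ether for attack by chloride. The 7-methyl ether has no such chelate, and the aryl ester should survive at low temperature.

## Compound list

1 | 2-hydroxy-4,6-dimethoxybenzaldehyde | O=Cc1c(O)cc(OC)cc1OC | starting material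
2 | 2-hydroxy-4,6-dimethoxyphenyl formate | O=COc1c(O)cc(OC)cc1OC | intermediate (not isolated)
3 | 3,5-dimethoxybenzene-1,2-diol | COc1cc(O)c(O)c(OC)c1 | intermediate
4 | 3-(hydroxymethyl)-4,6-dimethoxybenzene-1,2-diol (formed as its magnesium salt) | OCc1c(O)c(O)c(OC)cc1OC | intermediate (not isolated)
5 | 2,3-dihydroxy-4,6-dimethoxybenzaldehyde | O=Cc1c(O)c(O)c(OC)cc1OC | intermediate
6 | 3-[(tert-butyldimethylsilyl)oxy]-2-hydroxy-4,6-dimethoxybenzaldehyde | O=Cc1c(O)c(O[Si](C)(C)C(C)(C)C)c(OC)cc1OC | intermediate
7 | 1-phenylvinylboronic acid | C=C(B(O)O)c1ccccc1 | starting material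
8 | 3-[(tert-butyldimethylsilyl)oxy]-4,6-dimethoxy-2-[(1-phenylethenyl)oxy]benzaldehyde | COc1cc(OC)c(C=O)c(OC(=C)c2ccccc2)c1O[Si](C)(C)C(C)(C)C | intermediate
9 | 8-[(tert-butyldimethylsilyl)oxy]-5,7-dimethoxy-2-phenyl-4H-chromen-4-one | COc1cc(OC)c2c(=O)cc(-c3ccccc3)oc2c1O[Si](C)(C)C(C)(C)C | intermediate
10 | butyric anhydride | CCCC(=O)OC(=O)CCC | starting material
11 | 8-hydroxy-5,7-dimethoxy-2-phenyl-4H-chromen-4-one (formed as its tetrabutylammonium phenoxide) | COc1cc(OC)c2c(=O)cc(-c3ccccc3)oc2c1O | intermediate (not isolated)
12 | 5,7-dimethoxy-4-oxo-2-phenyl-4H-chromen-8-yl butanoate | CCCC(=O)Oc1c(OC)cc(OC)c2c(=O)cc(-c3ccccc3)oc12 | intermediate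
13 | 4,6-dimethoxy-7-oxo-1a-phenyl-1a,7a-dihydro-7H-oxireno[2,3-b]chromen-3-yl butanoate (2,3-epoxide of 12; racemic, cis-fused, one enantiomer drawn) | O=C1[C@@H]2O[C@]2(c3ccccc3)Oc4c1c(OC)cc(OC)c4OC(=O)CCC | intermediate (not isolated)
14 | 3-hydroxy-5,7-dimethoxy-4-oxo-2-phenyl-4H-chromen-8-yl butanoate | CCCC(=O)Oc1c(OC)cc(OC)c2c(=O)c(O)c(-c3ccccc3)oc12 | intermediate
15 | 3,5-dihydroxy-7-methoxy-4-oxo-2-phenyl-4H-chromen-8-yl butanoate | CCCC(=O)Oc1c(OC)cc(O)c2c(=O)c(O)c(-c3ccccc3)oc12 | target

## Step count and least certain steps

Total step count: 8. Longest linear sequence: 8 steps (from 1; compounds 7 and 10 are bought).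

**Step 5 (key step, proposed new method).** The acyl radical is nucleophilic and the enol ether is electron-rich, so closure may be slow. Intermolecular addition of tert-butoxyl or methyl radicals to the styrene-type double bond, oxidation of the acyl radical to the acid, or stalling of the C2 radical before it is oxidised could then take over.
Fallback (ionic, known chemistry), setting out from 6 and returning at 9: addition of PhC≡CLi (2.2 equiv, THF, −78 °C, cold acidic quench to limit silyl migration) to the aldehyde would give 1-{3-[(tert-butyldimethylsilyl)oxy]-2-hydroxy-4,6-dimethoxyphenyl}-3-phenylprop-2-yn-1-ol F1. Oxidation with MnO2 in CH2Cl2 would give the ynone 1-{3-[(tert-butyldimethylsilyl)oxy]-2-hydroxy-4,6-dimethoxyphenyl}-3-phenylprop-2-yn-1-one F2. Diethylamine in ethanol would add to the ynone to give the enaminone (E)-3-(diethylamino)-1-{3-[(tert-butyldimethylsilyl)oxy]-2-hydroxy-4,6-dimethoxyphenyl}-3-phenylprop-2-en-1-one F3. On warming, the phenol attacks the amine-bearing carbon and diethylamine is lost, which closes ring C in the flavone sense only and gives 9.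

**Step 4 (Chan–Lam coupling).** The phenol is chelated and has substituents on both ortho positions, so transmetalation and C–O bond formation may be slow. Protodeboronation and oligomerisation of the alpha-styrenylboronic acid could then consume the coupling partner.
Fallback, setting out from 6 and returning at 8: the C–O bond is made at an sp3 carbon and the alkene is formed afterwards. Mitsunobu etherification of 6 with 2-bromo-1-phenylethanol (PPh3, DIAD, THF) would give racemic 2-(2-bromo-1-phenylethoxy)-3-[(tert-butyldimethylsilyl)oxy]-4,6-dimethoxybenzaldehyde F4. Dehydrobromination with DBU in warm MeCN removes the benzylic, oxygen-activated hydrogen and the primary bromide to give the 1,1-disubstituted enol ether 8.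

**Step 2 (ortho-formylation of the catechol).** The catecholate may bind magnesium as a chelate and block delivery of formaldehyde to the ortho carbon, and the electron-rich catechol may oxidise during the long reflux.
Fallback, setting out from 3 and returning at 5: directed ortho-metalation in place of phenoxide-directed formylation. Protection with MOMCl and iPr2NEt would give 1,2-bis(methoxymethoxy)-3,5-dimethoxybenzene F5. Lithiation with n-BuLi and TMEDA in THF at the carbon between the MOM ether and a methyl ether (the MOM group being the stronger director), followed by DMF, would give 2,3-bis(methoxymethoxy)-4,6-dimethoxybenzaldehyde F6. HCl in methanol removes both acetals to give 5.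

**Step 7 (epoxidation and isomerisation).** The dioxirane may oxidise the electron-rich ring A faster than the enone double bond, or the epoxide may open with ring contraction instead of simple proton loss.
Fallback, setting out from 9 and returning at 14: the 3-oxygen is introduced through the C3 anion. Lithiation of 9 at C3 with LDA (LiN(iPr)2, THF, −78 °C), trapping with B(OMe)3 and oxidation with H2O2 and AcOH would give 8-[(tert-butyldimethylsilyl)oxy]-3-hydroxy-5,7-dimethoxy-2-phenyl-4H-chromen-4-one F7. Benzylation (BnBr, K2CO3, acetone) would give 3-(benzyloxy)-8-[(tert-butyldimethylsilyl)oxy]-5,7-dimethoxy-2-phenyl-4H-chromen-4-one F8. Desilylative acylation as in step 6 (Bu4NF, then 10) would give 3-(benzyloxy)-5,7-dimethoxy-4-oxo-2-phenyl-4H-chromen-8-yl butanoate F9. Hydrogenolysis (H2, Pd/C, EtOAc) removes the benzyl group to give 14.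

## Further compounds

F1 | step 5 | 1-{3-[(tert-butyldimethylsilyl)oxy]-2-hydroxy-4,6-dimethoxyphenyl}-3-phenylprop-2-yn-1-ol (racemic) | OC(C#Cc1ccccc1)c1c(O)c(O[Si](C)(C)C(C)(C)C)c(OC)cc1OC
F2 | step 5 | 1-{3-[(tert-butyldimethylsilyl)oxy]-2-hydroxy-4,6-dimethoxyphenyl}-3-phenylprop-2-yn-1-one | O=C(C#Cc1ccccc1)c1c(O)c(O[Si](C)(C)C(C)(C)C)c(OC)cc1OC
F3 | step 5 | (E)-3-(diethylamino)-1-{3-[(tert-butyldimethylsilyl)oxy]-2-hydroxy-4,6-dimethoxyphenyl}-3-phenylprop-2-en-1-one | CCN(CC)/C(=C/C(=O)c1c(O)c(O[Si](C)(C)C(C)(C)C)c(OC)cc1OC)c1ccccc1
F4 | step 4 | 2-(2-bromo-1-phenylethoxy)-3-[(tert-butyldimethylsilyl)oxy]-4,6-dimethoxybenzaldehyde (racemic) | O=Cc1c(OC(CBr)c2ccccc2)c(O[Si](C)(C)C(C)(C)C)c(OC)cc1OC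
F5 | step 2 | 1,2-bis(methoxymethoxy)-3,5-dimethoxybenzene | COCOc1cc(OC)cc(OC)c1OCOC
F6 | step 2 | 2,3-bis(methoxymethoxy)-4,6-dimethoxybenzaldehyde | COCOc1c(C=O)c(OC)cc(OC)c1OCOC
F7 | step 7 | 8-[(tert-butyldimethylsilyl)oxy]-3-hydroxy-5,7-dimethoxy-2-phenyl-4H-chromen-4-one | COc1cc(OC)c2c(=O)c(O)c(-c3ccccc3)oc2c1O[Si](C)(C)C(C)(C)C
F8 | step 7 | 3-(benzyloxy)-8-[(tert-butyldimethylsilyl)oxy]-5,7-dimethoxy-2-phenyl-4H-chromen-4-one | COc1cc(OC)c2c(=O)c(OCc3ccccc3)c(-c3ccccc3)oc2c1O[Si](C)(C)C(C)(C)C
F9 | step 7 | 3-(benzyloxy)-5,7-dimethoxy-4-oxo-2-phenyl-4H-chromen-8-yl butanoate | CCCC(=O)Oc1c(OC)cc(OC)c2c(=O)c(OCc3ccccc3)c(-c3ccccc3)oc12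
A1 | alternative 1 | (E)-3'-(benzyloxy)-2',6'-dihydroxy-4'-methoxychalcone | O=C(/C=C/c1ccccc1)c1c(O)cc(OC)c(OCc2ccccc2)c1O
A2 | alternative 1 | 3-(benzyloxy)-4-methoxy-6-[(E)-2-oxo-4-phenylbut-3-en-1-yl]-2H-pyran-2-one | O=C(Cc1cc(OC)c(OCc2ccccc2)c(=O)o1)/C=C/c1ccccc1
A3 | alternative 2 | 3-(benzyloxy)-5,8-dihydroxy-7-methoxyflavone | COc1cc(O)c2c(=O)c(OCc3ccccc3)c(-c3ccccc3)oc2c1O
A4 | alternative 2 | 4-[5-(benzyloxy)-4-oxo-6-phenyl-4H-pyran-2-yl]-4-hydroxy-3-methoxycyclobut-2-en-1-one (racemic) | COC1=CC(=O)C1(O)c1cc(=O)c(OCc2ccccc2)c(-c2ccccc2)o1
A5 | alternative 3 | 3-(benzyloxy)-8-hydroxy-5,7-dimethoxyflavone | COc1cc(OC)c2c(=O)c(OCc3ccccc3)c(-c3ccccc3)oc2c1O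
A6 | alternative 3 | ethyl 2-(benzyloxy)-3-oxo-3-phenylpropanoate (racemic) | CCOC(=O)C(OCc1ccccc1)C(=O)c1ccccc1
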